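**Strategy**

Ring B is grown on the ether oxygen of ring A instead of being coupled to it. Its pattern (ether oxygen on C1', hydroxyl on C2', methyl on C4', carbon substituent on C6') matches an aryloxymethyl ketone (C1'–C2') linked through C3'–C4'(CH3)=C5' to an α-keto ester at C6'. One base-mediated operation forms the C1'–C6' bond by intramolecular aldol condensation, aromatises ring B to the C2' phenol and leaves the hindered diaryl ether and the C6' ester in place. The precursor is the (Z)-2-ene-1,5-dione keto ester 21, tethered through oxygen to a brominated ring A whose (R)-1,3-diol is masked as a bis(triethylsilyl) ether.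

Key step: step 11

**Remarks on the chemistry**

- Ring A is numbered from the carboxyl-bearing carbon (C1), ring B from the ether carbon (C1').
- "ArO" stands for 2-bromo-3-methoxy-4-[(1R)-3-methyl-1,3-bis(triethylsilyloxy)butyl]phenoxy.
- Assumption: 19 and 21 will form as E/Z and keto–enol mixtures. 21 is drawn as the Z diketone, since every isomer converges on 24 in step 11.
- The C3' carboxyl that activates the Michael donor is an allyl ester, removable under near-neutral conditions beside the ethyl keto ester.
- The diol is carried as two triethylsilyl ethers, so the final unmasking needs fluoride only and no acid reaches the benzylic carbinol.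

**Route**

Step 1
Reactants: 1 2-bromoresorcinol
Product: 3 3-bromo-2,4-dihydroxybenzaldehyde, via aryl iminium salt 2 (not isolated)
Conditions: POCl3, DMF, MeCN, 0 °C → rt; then H2O, 50 °C
Reagents that add atoms: N,N-dimethylformamide CN(C)C=O; water O
Why: Vilsmeier–Haack formylation, in which the chloroiminium ion attacks the only position that is ortho to one hydroxyl and para to the other (C2 being blocked by bromine) and hydrolysis of iminium 2 releases the aldehyde.

Step 2
Reactants: 3 3-bromo-2,4-dihydroxybenzaldehyde; 4 2-chloro-N-methoxy-N-methylacetamide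
Product: 5 2-(2-bromo-4-formyl-3-hydroxyphenoxy)-N-methoxy-N-methylacetamide
Conditions: CsHCO3, MeCN, 80 °C
Reagents that add atoms: none
Why: Williamson etherification under bicarbonate should be selective for the hydroxyl para to the formyl group, which is the more acidic and is not held in a hydrogen bond to the aldehyde, and it installs C1' together with C2' at the acyl oxidation level.

Step 3
Reactants: 5 2-(2-bromo-4-formyl-3-hydroxyphenoxy)-N-methoxy-N-methylacetamide
Product: 6 2-(2-bromo-4-formyl-3-methoxyphenoxy)-N-methoxy-N-methylacetamide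
Conditions: MeI, K2CO3, DMF, 40 °C
Reagents that add atoms: iodomethane CI
Why: Williamson methylation of the remaining, hydrogen-bonded phenol under carbonate conditions, with no other site acidic enough to compete.

Step 4
Reactants: 6 2-(2-bromo-4-formyl-3-methoxyphenoxy)-N-methoxy-N-methylacetamide; 7 2-methylallylmagnesium chloride
Product: 9 2-{2-bromo-4-[(1R)-1-hydroxy-3-methylbut-3-en-1-yl]-3-methoxyphenoxy}-N-methoxy-N-methylacetamide, via borinate ester 8 (not isolated)
Conditions: (+)-Ipc2BOMe (from (−)-α-pinene), 7 (slight deficit to the borinate), Et2O, −78 °C → rt; then 6, −78 °C; then NaBO3·4H2O, THF/H2O, rt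
Reagents that add atoms: none
Why: Brown asymmetric methallylboration, in which the borane of the (−)-α-pinene series delivers the methallyl group through a closed chair transition state to the Re face of the aldehyde and so sets the (R)-carbinol, while the amide is inert to the allylborane and mild perborate oxidation cleaves borinate 8.

Step 5
Reactants: 9 2-{2-bromo-4-[(1R)-1-hydroxy-3-methylbut-3-en-1-yl]-3-methoxyphenoxy}-N-methoxy-N-methylacetamide
Product: 10 2-{2-bromo-4-[(1R)-1,3-dihydroxy-3-methylbutyl]-3-methoxyphenoxy}-N-methoxy-N-methylacetamide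
Conditions: Co(acac)2 (cat.), PhSiH3, O2 (1 atm), THF, rt
Reagents that add atoms: dioxygen O=O
Why: Mukaiyama hydration, in which hydrogen-atom transfer from a cobalt hydride to the 1,1-disubstituted alkene gives the tertiary radical that is trapped by O2 and reduced to the Markovnikov tertiary alcohol, without touching the aryl bromide, the amide or the stereocentre.

Step 6
Reactants: 10 2-{2-bromo-4-[(1R)-1,3-dihydroxy-3-methylbutyl]-3-methoxyphenoxy}-N-methoxy-N-methylacetamide
Product: 11 2-(ArO)-N-methoxy-N-methylacetamide, the bis(triethylsilyl) ether of 10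
Conditions: Et3SiOTf, 2,6-lutidine, CH2Cl2, −78 → 0 °C
Reagents that add atoms: triethylsilyl trifluoromethanesulfonate CC[Si](CC)(CC)OS(=O)(=O)C(F)(F)F
Why: Silyl ether formation with a silyl triflate, which is reactive enough for the tertiary hydroxyl and gives ethers that should survive the enolate, palladium, amidine, hydride and organolithium steps ahead.

Step 7
Reactants: 11 2-(ArO)-N-methoxy-N-methylacetamide; 12 allyl acetate
Product: 14 allyl 4-(ArO)-3-oxobutanoate, via tetrahedral lithium adduct 13 (not isolated)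
Conditions: LiN(i-Pr)2, 12, THF, −78 °C; then 11, −78 → −40 °C; AcOH quench
Reagents that add atoms: none
Why: Crossed Claisen-type acylation of an ester enolate by a Weinreb amide, in which the chelated adduct 13 persists until the quench so that the β-keto ester is formed only on work-up and is not attacked again.

Step 8
Reactants: 15 diethyl oxalate; 16 1-propynylmagnesium bromide
Product: 18 ethyl 2-oxopent-3-ynoate, via magnesium hemiketal 17 (not isolated)
Conditions: 16 added slowly to 15 (excess), THF, −78 °C; AcOH quench at −78 °C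
Reagents that add atoms: none
Why: Mono-acylation of an alkynyl Grignard reagent by an oxalate diester, in which hemiketal 17 is stable at −78 °C and collapses to the ynone only on quenching, which prevents a second addition.

Step 9
Reactants: 14 allyl 4-(ArO)-3-oxobutanoate; 18 ethyl 2-oxopent-3-ynoate
Product: 19 1-allyl 6-ethyl 2-[(ArO)acetyl]-3-methyl-5-oxohex-3-enedioate (E/Z and enol mixture)
Conditions: Et3N (cat.), CH2Cl2, −20 → 0 °C
Reagents that add atoms: none
Why: Base-catalysed Michael addition of a 1,3-dicarbonyl compound to an alkynone forms the C3'–C4' bond at the methyl-bearing β-carbon of 18, and the very acidic C3'–H of the adduct keeps it as a stabilised enol(ate), so C1' does not enolise and the ring does not close prematurely.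

Step 10
Reactants: 19 1-allyl 6-ethyl 2-[(ArO)acetyl]-3-methyl-5-oxohex-3-enedioate
Product: 21 ethyl (3Z)-7-(ArO)-4-methyl-2,6-dioxohept-3-enoate, via β-keto acid 20 (not isolated)
Conditions: Pd(OAc)2 (cat.), PPh3, HCO2H/Et3N (acid in slight excess), THF, 0 °C → rt; used without storage
Reagents that add atoms: none
Why: Tsuji deallylation–decarboxylation, in which zerovalent palladium formed in the flask ionises the allyl ester, formate reduces the π-allyl complex to propene and the doubly activated acid 20 loses CO2 at room temperature, in an aprotic, slightly acidic buffer that should spare the ethyl keto ester, the silyl ethers and the hindered aryl bromide.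

Step 11
Reactants: 21 ethyl (3Z)-7-(ArO)-4-methyl-2,6-dioxohept-3-enoate
Product: 24 ethyl 2-(ArO)-3-hydroxy-5-methylbenzoate, via aldol adduct 22 (not isolated), via cyclohexadienone 23 (not isolated)
Conditions: DBU, MeCN (high dilution), rt → 45 °C
Reagents that add atoms: none
Why: DBU deprotonates 21 reversibly, mostly at the doubly activated C3' to a dienolate that is unproductive but scrambles the C4'=C5' geometry, while the small equilibrium share of the C1' enolate of the aryloxymethyl ketone adds to the C6' ketone of the keto ester to give aldol 22; E1cB loss of water gives dienone 23, whose C3' methylene tautomerises irreversibly to the C2' phenol. The closest known reaction type is the intramolecular aldol condensation of 2-ene-1,5-diones to phenols, as when 2-methylpyrylium salts are opened by hydroxide and reclose. Ring B closes in a 6-(enolendo)-exo-trig mode, since both C1' and C2' of the enolate lie inside the new ring and the C6' carbonyl oxygen lies outside it. No stereocentre is formed, and the remote silyl-protected (R)-carbinol is not affected. The step needs site selectivity for C1'–C6' bond formation and chemoselectivity for the ketone over both ester carbonyls: only C1' can reach an electrophile through a six-membered transition state, the C6' ketone is the most electrophilic carbonyl, and bromine in place of a carboxyl group at C1 leaves no acyl acceptor on ring A for a competing five-membered closure.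

Step 12
Reactants: 24 ethyl 2-(ArO)-3-hydroxy-5-methylbenzoate
Product: 25 2-(ArO)-3-(hydroxymethyl)-5-methylphenol
Conditions: i-Bu2AlH (excess), CH2Cl2, −78 → 0 °C; aq. potassium sodium tartrate
Reagents that add atoms: none
Why: Hydride reduction of an aryl ester to the benzylic alcohol, with the phenol first converted to its aluminium phenoxide and the aryl bromide and silyl ethers inert at low temperature.

Step 13
Reactants: 25 2-(ArO)-3-(hydroxymethyl)-5-methylphenol
Product: 26 bis(tert-butyldimethylsilyl) ether of 25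
Conditions: TBSCl, imidazole, DMF, rt
Reagents that add atoms: tert-butyldimethylsilyl chloride CC(C)(C)[Si](C)(C)Cl
Why: Silylation of the phenol and the primary benzylic alcohol removes the last acidic protons before the organolithium step and uses groups that fall to the same reagent as the triethylsilyl ethers.

Step 14
Reactants: 26 bis(tert-butyldimethylsilyl) ether of 25
Product: 28 6-[2-(tert-butyldimethylsilyloxy)-6-(tert-butyldimethylsilyloxymethyl)-4-methylphenoxy]-2-methoxy-3-[(1R)-3-methyl-1,3-bis(triethylsilyloxy)butyl]benzoic acid, via aryllithium 27 (not isolated)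
Conditions: t-BuLi (2.1 equiv), THF, −78 °C; then dry CO2, −78 → 0 °C; dilute aq. HCl to pH 3–4; crude acid taken on
Reagents that add atoms: carbon dioxide O=C=O
Why: Bromine–lithium exchange followed by carboxylation, in which exchange at −78 °C outruns any deprotonation, the aryllithium 27 is stabilised by its two flanking oxygens and CO2 trapping puts the carboxyl group on C1.

Step 15
Reactants: 28 the tetrasilylated benzoic acid
Product: 29 6-[2-hydroxy-6-(hydroxymethyl)-4-methylphenoxy]-3-[(1R)-1,3-dihydroxy-3-methylbutyl]-2-methoxybenzoic acid (CNP0452050.1)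
Conditions: Bu4NF, AcOH, THF, 0 °C → rt
Reagents that add atoms: none
Why: Global fluoride-mediated desilylation cleaves all four silyl ethers at silicon under buffered, non-acidic conditions, so the benzylic (R)-carbinol should be neither ionised nor epimerised.

**Compound list**

1 | 2-bromoresorcinol | Oc1cccc(O)c1Br | starting material
2 | N-[(3-bromo-2,4-dihydroxyphenyl)methylidene]-N-methylmethanaminium chloride | C[N+](C)=Cc1ccc(O)c(Br)c1O.[Cl-] | intermediate (not isolated)
3 | 3-bromo-2,4-dihydroxybenzaldehyde | O=Cc1ccc(O)c(Br)c1O | intermediate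
4 | 2-chloro-N-methoxy-N-methylacetamide | CON(C)C(=O)CCl | starting material
5 | 2-(2-bromo-4-formyl-3-hydroxyphenoxy)-N-methoxy-N-methylacetamide | CON(C)C(=O)COc1ccc(C=O)c(O)c1Br | intermediate
6 | 2-(2-bromo-4-formyl-3-methoxyphenoxy)-N-methoxy-N-methylacetamide | COc1c(C=O)ccc(OCC(=O)N(C)OC)c1Br | intermediate
7 | 2-methylallylmagnesium chloride | CC(=C)C[Mg]Cl | starting material
8 | O-diisopinocampheylboryl derivative of 9 (isopinocampheyl groups of the (−)-α-pinene series) | COc1c([C@H](OB([C@H]2C[C@H]3C[C@@H]([C@@H]2C)C3(C)C)[C@H]2C[C@H]3C[C@@H]([C@@H]2C)C3(C)C)CC(C)=C)ccc(OCC(=O)N(C)OC)c1Br | intermediate (not isolated)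
9 | 2-{2-bromo-4-[(1R)-1-hydroxy-3-methylbut-3-en-1-yl]-3-methoxyphenoxy}-N-methoxy-N-methylacetamide | COc1c([C@H](O)CC(C)=C)ccc(OCC(=O)N(C)OC)c1Br | intermediate
10 | 2-{2-bromo-4-[(1R)-1,3-dihydroxy-3-methylbutyl]-3-methoxyphenoxy}-N-methoxy-N-methylacetamide | COc1c([C@H](O)CC(C)(C)O)ccc(OCC(=O)N(C)OC)c1Br | intermediate
11 | 2-{2-bromo-3-methoxy-4-[(1R)-3-methyl-1,3-bis(triethylsilyloxy)butyl]phenoxy}-N-methoxy-N-methylacetamide | COc1c([C@H](O[Si](CC)(CC)CC)CC(C)(C)O[Si](CC)(CC)CC)ccc(OCC(=O)N(C)OC)c1Br | intermediate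
12 | allyl acetate | CC(=O)OCC=C | starting material
13 | lithium alkoxide of the tetrahedral adduct of 11 with the allyl acetate enolate | COc1c([C@H](O[Si](CC)(CC)CC)CC(C)(C)O[Si](CC)(CC)CC)ccc(OCC(O[Li])(CC(=O)OCC=C)N(C)OC)c1Br | intermediate (not isolated)
14 | allyl 4-(ArO)-3-oxobutanoate | COc1c([C@H](O[Si](CC)(CC)CC)CC(C)(C)O[Si](CC)(CC)CC)ccc(OCC(=O)CC(=O)OCC=C)c1Br | intermediate
15 | diethyl oxalate | CCOC(=O)C(=O)OCC | starting material
16 | 1-propynylmagnesium bromide | CC#C[Mg]Br | starting material
17 | bromomagnesium hemiketal alkoxide of the mono-adduct | CC#CC(O[Mg]Br)(OCC)C(=O)OCC | intermediate (not isolated)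
18 | ethyl 2-oxopent-3-ynoate | CC#CC(=O)C(=O)OCC | intermediate
19 | 1-allyl 6-ethyl 2-[(ArO)acetyl]-3-methyl-5-oxohex-3-enedioate (E/Z mixture, C2 configurationally labile) | COc1c([C@H](O[Si](CC)(CC)CC)CC(C)(C)O[Si](CC)(CC)CC)ccc(OCC(=O)C(C(=O)OCC=C)C(C)=CC(=O)C(=O)OCC)c1Br | intermediate
20 | 2-[(ArO)acetyl]-6-ethoxy-3-methyl-5,6-dioxohex-3-enoic acid | COc1c([C@H](O[Si](CC)(CC)CC)CC(C)(C)O[Si](CC)(CC)CC)ccc(OCC(=O)C(C(=O)O)C(C)=CC(=O)C(=O)OCC)c1Br | intermediate (not isolated)
21 | ethyl (3Z)-7-(ArO)-4-methyl-2,6-dioxohept-3-enoate | COc1c([C@H](O[Si](CC)(CC)CC)CC(C)(C)O[Si](CC)(CC)CC)ccc(OCC(=O)C/C(C)=C\C(=O)C(=O)OCC)c1Br | intermediate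
22 | ethyl 6-(ArO)-1-hydroxy-3-methyl-5-oxocyclohex-2-ene-1-carboxylate | COc1c([C@H](O[Si](CC)(CC)CC)CC(C)(C)O[Si](CC)(CC)CC)ccc(OC2C(=O)CC(C)=CC2(O)C(=O)OCC)c1Br | intermediate (not isolated)
23 | ethyl 2-(ArO)-5-methyl-3-oxocyclohexa-1,5-diene-1-carboxylate | COc1c([C@H](O[Si](CC)(CC)CC)CC(C)(C)O[Si](CC)(CC)CC)ccc(OC2=C(C(=O)OCC)C=C(C)CC2=O)c1Br | intermediate (not isolated)
24 | ethyl 2-(ArO)-3-hydroxy-5-methylbenzoate | COc1c([C@H](O[Si](CC)(CC)CC)CC(C)(C)O[Si](CC)(CC)CC)ccc(Oc2c(O)cc(C)cc2C(=O)OCC)c1Br | intermediate
25 | 2-(ArO)-3-(hydroxymethyl)-5-methylphenol | COc1c([C@H](O[Si](CC)(CC)CC)CC(C)(C)O[Si](CC)(CC)CC)ccc(Oc2c(O)cc(C)cc2CO)c1Br | intermediate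
26 | bis(tert-butyldimethylsilyl) ether of 25 | COc1c([C@H](O[Si](CC)(CC)CC)CC(C)(C)O[Si](CC)(CC)CC)ccc(Oc2c(O[Si](C)(C)C(C)(C)C)cc(C)cc2CO[Si](C)(C)C(C)(C)C)c1Br | intermediate
27 | aryllithium from 26 (lithium in place of bromine at C1) | COc1c([C@H](O[Si](CC)(CC)CC)CC(C)(C)O[Si](CC)(CC)CC)ccc(Oc2c(O[Si](C)(C)C(C)(C)C)cc(C)cc2CO[Si](C)(C)C(C)(C)C)c1[Li] | intermediate (not isolated)
28 | 6-[2-(tert-butyldimethylsilyloxy)-6-(tert-butyldimethylsilyloxymethyl)-4-methylphenoxy]-2-methoxy-3-[(1R)-3-methyl-1,3-bis(triethylsilyloxy)butyl]benzoic acid | COc1c([C@H](O[Si](CC)(CC)CC)CC(C)(C)O[Si](CC)(CC)CC)ccc(Oc2c(O[Si](C)(C)C(C)(C)C)cc(C)cc2CO[Si](C)(C)C(C)(C)C)c1C(=O)O | intermediate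
29 | 6-[2-hydroxy-6-(hydroxymethyl)-4-methylphenoxy]-3-[(1R)-1,3-dihydroxy-3-methylbutyl]-2-methoxybenzoic acid | COc1c([C@H](O)CC(C)(C)O)ccc(Oc2c(O)cc(C)cc2CO)c1C(=O)O | target

**Step count and risk**

Total steps: 15. Longest linear sequence: 14 (steps 1–7 and 9–15 from 2-bromoresorcinol); step 8 is a one-step branch.

Steps most likely to fail:

1. Step 11. The substrate may rest as the C3' dienolate, close reversibly through oxygen to a pyranol, or condense intermolecularly at the keto ester, so that C1'–C6' closure stays slow. Fallback, from 21 back to 24: silylate both ketones with Me3SiOTf/Et3N (CH2Cl2, 0 °C) to the bis(trimethylsilyl) trienol ether F1. Heating in toluene should bring about thermal disrotatory 6π-electrocyclisation to the cyclohexadiene F2, which aromatises by loss of trimethylsilanol to the aryl trimethylsilyl ether F3. Brief methanolysis (MeOH, cat. AcOH) returns 24. The same C1'–C6' bond is then made pericyclically from a neutral triene and not by enolate addition.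

2. Step 10. The π-allyl complex may C-allylate the stabilised carbanion of 19, palladium hydride may reduce the electron-poor alkene, or the freed ene-dione may cyclise uncontrolled during work-up. Fallback, from 11 back to 21: acylate LiCH2CO2t-Bu with 11 to the tert-butyl β-keto ester F4, add it to 18 as in step 9 to the tert-butyl Michael adduct F5, and cleave the tert-butyl ester with Me3SiOTf/2,6-lutidine (CH2Cl2, 0 °C) to the trimethylsilyl ester F6. Aqueous work-up hydrolyses F6 to 20, which decarboxylates to 21. No palladium and no allyl electrophile are involved.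

3. Step 9. The ynone keto ester may oligomerise under amine catalysis, or the donor may add reversibly to the keto carbonyl in place of the β-carbon. Fallback, from 18 (with 14) back to 19: hydroiodinate 18 with NaI/AcOH to ethyl (Z)-4-iodo-2-oxopent-3-enoate F7. The stoichiometric caesium enolate of 14 (Cs2CO3, MeCN, 0 °C) then displaces iodide at C4' by addition–elimination and gives 19 from a less polymerisation-prone acceptor.

Further compounds

F1 | step 11 | ethyl 7-(ArO)-4-methyl-2,6-bis(trimethylsilyloxy)hepta-2,4,6-trienoate (bis(trimethylsilyl) trienol ether) | COc1c([C@H](O[Si](CC)(CC)CC)CC(C)(C)O[Si](CC)(CC)CC)ccc(OC=C(O[Si](C)(C)C)C=C(C)C=C(O[Si](C)(C)C)C(=O)OCC)c1Br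
F2 | step 11 | ethyl 6-(ArO)-3-methyl-1,5-bis(trimethylsilyloxy)cyclohexa-2,4-diene-1-carboxylate (cyclohexadiene) | COc1c([C@H](O[Si](CC)(CC)CC)CC(C)(C)O[Si](CC)(CC)CC)ccc(OC2C(O[Si](C)(C)C)=CC(C)=CC2(O[Si](C)(C)C)C(=O)OCC)c1Br
F3 | step 11 | ethyl 2-(ArO)-5-methyl-3-(trimethylsilyloxy)benzoate (aryl trimethylsilyl ether) | COc1c([C@H](O[Si](CC)(CC)CC)CC(C)(C)O[Si](CC)(CC)CC)ccc(Oc2c(O[Si](C)(C)C)cc(C)cc2C(=O)OCC)c1Br
F4 | step 10 | tert-butyl 4-(ArO)-3-oxobutanoate | COc1c([C@H](O[Si](CC)(CC)CC)CC(C)(C)O[Si](CC)(CC)CC)ccc(OCC(=O)CC(=O)OC(C)(C)C)c1Br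
F5 | step 10 | 1-tert-butyl 6-ethyl 2-[(ArO)acetyl]-3-methyl-5-oxohex-3-enedioate | COc1c([C@H](O[Si](CC)(CC)CC)CC(C)(C)O[Si](CC)(CC)CC)ccc(OCC(=O)C(C(=O)OC(C)(C)C)C(C)=CC(=O)C(=O)OCC)c1Br
F6 | step 10 | 6-ethyl 1-trimethylsilyl 2-[(ArO)acetyl]-3-methyl-5-oxohex-3-enedioate | COc1c([C@H](O[Si](CC)(CC)CC)CC(C)(C)O[Si](CC)(CC)CC)ccc(OCC(=O)C(C(=O)O[Si](C)(C)C)C(C)=CC(=O)C(=O)OCC)c1Br
F7 | step 9 | ethyl (Z)-4-iodo-2-oxopent-3-enoate | C/C(I)=C/C(=O)C(=O)OCC
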